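Numbering the chain from the carboxyl carbon (C1), everything rests on the C9–C10 disconnection, the bond between the C9 methylene and the vinylic C10–H carbon of the (Z)-C10=C11 olefin, whose C11 bears the methyl and the three-carbon tether to the anhydride ring. A Zweifel olefination exploits this pattern, forming the bond and setting the Z geometry in one operation: a primary C9 alkyllithium (C1–C9, with the citronellol-derived C3 stereocentre and a Still–Wittig-derived (Z)-C6=C7 olefin) adds to an (E)-alkenyl pinacol boronate (C10–C14 plus 3-furyl); iodine/methoxide then induces 1,2-migration and anti-elimination with inversion of olefin geometry. The furan, a masked maleic anhydride ring, is unveiled last by photooxygenation and Jones oxidation.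

Key step: step 10

Remark: (R)-citronellol of high enantiomeric purity is assumed as the only source of the C3 stereocentre; the photooxygenation is drawn as the 4-alkyl-5-hydroxybutenolide, and a regioisomeric hydroxybutenolide would be oxidised to the same anhydride in step 12.

Step 1
Reactants: 1 (R)-citronellol
Product: 2 tert-butyl{[(3R)-3,7-dimethyloct-6-en-1-yl]oxy}dimethylsilane
Conditions: TBSCl, imidazole, CH2Cl2, 0 °C → rt
Reagents that add atoms: tert-butyldimethylsilyl chloride CC(C)(C)[Si](C)(C)Cl
Why: Imidazole-promoted silylation of the primary alcohol masks C1–OH for the organometallic steps and does not involve the C3 stereocentre.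

Step 2
Reactants: 2 tert-butyl{[(3R)-3,7-dimethyloct-6-en-1-yl]oxy}dimethylsilane
Product: 4 (4R)-6-[(tert-butyldimethylsilyl)oxy]-4-methylhexanal, via ozonide 3 (not isolated)
Conditions: O3, CH2Cl2, −78 °C; then PPh3, −78 °C → rt
Reagents that add atoms: ozone [O-][O+]=O
Why: Ozonolysis of the only olefin with reductive work-up should cut off the isopropylidene carbon as acetone and leave the C6 aldehyde, with the silyl ether and the remote C3 stereocentre untouched.

Step 3
Reactants: 4 (4R)-6-[(tert-butyldimethylsilyl)oxy]-4-methylhexanal, 5 isopropenylmagnesium bromide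
Product: 6 (6R)-8-[(tert-butyldimethylsilyl)oxy]-2,6-dimethyloct-1-en-3-ol as a mixture of C3 epimers
Conditions: THF, −78 → 0 °C; aq. NH4Cl
Reagents that add atoms: none
Why: Grignard 1,2-addition to the aldehyde brings in C7, its methyl and C8; the new carbinol centre forms without control, which is harmless because it is destroyed in step 5.

Step 4
Reactants: 6 (6R)-8-[(tert-butyldimethylsilyl)oxy]-2,6-dimethyloct-1-en-3-ol as a mixture of C3 epimers
Product: 7 tributyl[({(6R)-8-[(tert-butyldimethylsilyl)oxy]-2,6-dimethyloct-1-en-3-yl}oxy)methyl]stannane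
Conditions: KH, THF, 0 °C; then Bu3SnCH2I, rt
Reagents that add atoms: tributyl(iodomethyl)stannane CCCC[Sn](CCCC)(CCCC)CI
Why: Williamson etherification of the potassium alkoxide with the reactive primary iodide should give the α-stannylmethyl ether required for tin–lithium exchange.

Step 5
Reactants: 7 tributyl[({(6R)-8-[(tert-butyldimethylsilyl)oxy]-2,6-dimethyloct-1-en-3-yl}oxy)methyl]stannane
Product: 9 (3Z,7R)-9-[(tert-butyldimethylsilyl)oxy]-3,7-dimethylnon-3-en-1-ol, via lithiomethyl ether 8 (not isolated)
Conditions: n-BuLi, THF, −78 °C; aq. NH4Cl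
Reagents that add atoms: none
Why: Tin–lithium exchange should trigger the Still–Wittig [2,3]-sigmatropic rearrangement, whose envelope transition state places the C5 chain pseudoaxial to avoid A(1,2) strain with the C7 methyl, so both carbinol epimers are expected to converge on the (Z)-C6=C7 olefin while the C8–C9 bond is formed.

Step 6
Reactants: 9 (3Z,7R)-9-[(tert-butyldimethylsilyl)oxy]-3,7-dimethylnon-3-en-1-ol
Product: 10 tert-butyl{[(3R,6Z)-9-iodo-3,7-dimethylnon-6-en-1-yl]oxy}dimethylsilane
Conditions: I2, PPh3, imidazole, CH2Cl2, 0 °C → rt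
Reagents that add atoms: iodine II
Why: Appel-type iodination converts the primary homoallylic alcohol into the iodide by SN2 displacement of the alkoxyphosphonium ion, without touching the olefin geometry or the silyl ether.

Step 7
Reactants: 11 (5-chloropent-1-yn-1-yl)trimethylsilane, 12 3-bromofuran
Product: 14 [5-(furan-3-yl)pent-1-yn-1-yl]trimethylsilane, via Grignard reagent 13 (not isolated)
Conditions: Mg, THF, reflux; then 12, NiCl2(dppp) (cat.), THF, 0 °C → reflux
Reagents that add atoms: none
Why: The primary alkyl Grignard reagent should undergo nickel-catalysed Kumada coupling at the sp2 C–Br bond of 3-bromofuran, while the silyl group keeps the alkyne terminus inert.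

Step 8
Reactants: 14 [5-(furan-3-yl)pent-1-yn-1-yl]trimethylsilane
Product: 15 3-(pent-4-yn-1-yl)furan
Conditions: K2CO3, MeOH, rt
Reagents that add atoms: none
Why: Methoxide-mediated protodesilylation cleaves the C(sp)–Si bond selectively and leaves the furan untouched.

Step 9
Reactants: 15 3-(pent-4-yn-1-yl)furan
Product: 16 2-[(1E)-5-(furan-3-yl)-2-methylpent-1-en-1-yl]-4,4,5,5-tetramethyl-1,3,2-dioxaborolane
Conditions: B2pin2, MeI, CuCl (cat.), Xantphos (cat.), NaOt-Bu, THF, rt
Reagents that add atoms: bis(pinacolato)diboron CC1(C)OB(OC1(C)C)B1OC(C)(C)C(C)(C)O1; iodomethane CI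
Why: Copper-catalysed borylcupration/methylation (formal syn-methylboration of a terminal alkyne) should place boron on the terminal carbon and methylate the internal alkenylcopper with retention, so boron and the new methyl end up cis, which is the (E)-alkenylboronate.

Step 10
Reactants: 10 tert-butyl{[(3R,6Z)-9-iodo-3,7-dimethylnon-6-en-1-yl]oxy}dimethylsilane, 16 2-[(1E)-5-(furan-3-yl)-2-methylpent-1-en-1-yl]-4,4,5,5-tetramethyl-1,3,2-dioxaborolane
Product: 20 tert-butyl{[(3R,6Z,10Z)-14-(furan-3-yl)-3,7,11-trimethyltetradeca-6,10-dien-1-yl]oxy}dimethylsilane, via alkyllithium 17 (not isolated), via lithium boronate 18 (not isolated), via β-iodoboronic ester 19 (not isolated)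
Conditions: t-BuLi (2.0 equiv), Et2O, −78 °C; then 16 in THF, −78 °C; then I2, THF/MeOH, −78 °C; then NaOMe, MeOH, −78 °C → rt; aq. Na2S2O3
Reagents that add atoms: none
Why: Iodine–lithium exchange gives primary alkyllithium 17, which adds to boron of 16 to form boronate 18; iodine then activates the electron-rich alkenyl group, the C9 alkyl group migrates from boron to C10 anti to the developing C–I bond, and methoxide attack on boron in β-iodoboronic ester 19 triggers anti-elimination of boron and iodide. This is a Zweifel olefination in its pinacol boronate form, a known transition-metal-free alkyl–alkenyl coupling. No ring is closed and no stereocentre remains in the product; the stereochemical element set is the C10=C11 geometry, controlled by the anti-migration/anti-elimination sequence, which converts the (E)-boronate (boron cis to the C11 methyl) into the (Z)-olefin (C9 cis to C12) with inversion. The step needs stereospecificity and chemoselectivity of iodine for the boronate over the C6=C7 olefin and the furan; the geometric purity of 16 from the syn-methylboration should secure the first and the much higher nucleophilicity of the anionic alkenylboronate at −78 °C the second. Addition of 17 to boron should outrun deprotonation of the furan, and the C3 stereocentre, the (Z)-C6=C7 olefin and the silyl ether lie away from all reacting sites.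

Step 11
Reactants: 20 tert-butyl{[(3R,6Z,10Z)-14-(furan-3-yl)-3,7,11-trimethyltetradeca-6,10-dien-1-yl]oxy}dimethylsilane
Product: 22 4-{(4Z,8Z,12R)-14-[(tert-butyldimethylsilyl)oxy]-4,8,12-trimethyltetradeca-4,8-dien-1-yl}-5-hydroxyfuran-2(5H)-one as a mixture of hemiacetal epimers, via furan endoperoxide 21 (not isolated)
Conditions: O2, hν (visible), tetraphenylporphyrin (cat.), i-Pr2NEt, CH2Cl2, −78 °C
Reagents that add atoms: dioxygen O=O
Why: Singlet oxygen should add [4+2] to the electron-rich furan faster than it undergoes the ene reaction with the trisubstituted olefins at −78 °C, and the hindered amine opens endoperoxide 21 by deprotonation at the less hindered bridgehead (Kornblum–DeLaMare type) to the γ-hydroxybutenolide, whose hemiacetal centre is oxidised away in step 12.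

Step 12
Reactants: 22 4-{(4Z,8Z,12R)-14-[(tert-butyldimethylsilyl)oxy]-4,8,12-trimethyltetradeca-4,8-dien-1-yl}-5-hydroxyfuran-2(5H)-one as a mixture of hemiacetal epimers
Product: 24 (3R,6Z,10Z)-14-(2,5-dioxo-2,5-dihydrofuran-3-yl)-3,7,11-trimethyltetradeca-6,10-dienoic acid, via desilylated alcohol 23 (not isolated)
Conditions: CrO3, H2SO4, H2O (Jones reagent), acetone, 0 °C → rt
Reagents that add atoms: water O
Why: Jones oxidation in aqueous acidic acetone should cleave the primary silyl ether, oxidise the liberated alcohol through the aldehyde hydrate to the carboxylic acid and oxidise the lactol to the anhydride carbonyl, while the isolated olefins and the non-enolisable β-stereocentre C3 are left alone.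

Compound list
1 | (R)-citronellol, (3R)-3,7-dimethyloct-6-en-1-ol | CC(C)=CCC[C@@H](C)CCO | starting material
2 | tert-butyl{[(3R)-3,7-dimethyloct-6-en-1-yl]oxy}dimethylsilane | CC(C)=CCC[C@@H](C)CCO[Si](C)(C)C(C)(C)C | intermediate
3 | ozonide of 2 (not isolated): tert-butyl{[(3R)-5-(5,5-dimethyl-1,2,4-trioxolan-3-yl)-3-methylpentyl]oxy}dimethylsilane, trioxolane centre unassigned | CC1(C)OOC(CC[C@@H](C)CCO[Si](C)(C)C(C)(C)C)O1 | intermediate
4 | (4R)-6-[(tert-butyldimethylsilyl)oxy]-4-methylhexanal | O=CCC[C@@H](C)CCO[Si](C)(C)C(C)(C)C | intermediate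
5 | isopropenylmagnesium bromide | CC(=C)[Mg]Br | starting material
6 | (6R)-8-[(tert-butyldimethylsilyl)oxy]-2,6-dimethyloct-1-en-3-ol, mixture of C3 epimers | CC(=C)C(O)CC[C@@H](C)CCO[Si](C)(C)C(C)(C)C | intermediate
7 | tributyl[({(6R)-8-[(tert-butyldimethylsilyl)oxy]-2,6-dimethyloct-1-en-3-yl}oxy)methyl]stannane, mixture of C3 epimers | CCCC[Sn](CCCC)(CCCC)COC(CC[C@@H](C)CCO[Si](C)(C)C(C)(C)C)C(C)=C | intermediate
8 | lithiomethyl ether of 6 (not isolated): ({[(6R)-8-[(tert-butyldimethylsilyl)oxy]-2,6-dimethyloct-1-en-3-yl]oxy}methyl)lithium | [Li]COC(CC[C@@H](C)CCO[Si](C)(C)C(C)(C)C)C(C)=C | intermediate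
9 | (3Z,7R)-9-[(tert-butyldimethylsilyl)oxy]-3,7-dimethylnon-3-en-1-ol | C/C(=C/CC[C@@H](C)CCO[Si](C)(C)C(C)(C)C)CCO | intermediate
10 | tert-butyl{[(3R,6Z)-9-iodo-3,7-dimethylnon-6-en-1-yl]oxy}dimethylsilane | C/C(=C/CC[C@@H](C)CCO[Si](C)(C)C(C)(C)C)CCI | intermediate
11 | (5-chloropent-1-yn-1-yl)trimethylsilane | C[Si](C)(C)C#CCCCCl | starting material
12 | 3-bromofuran | Brc1ccoc1 | starting material
13 | [5-(trimethylsilyl)pent-4-yn-1-yl]magnesium chloride (not isolated) | C[Si](C)(C)C#CCCC[Mg]Cl | intermediate
14 | [5-(furan-3-yl)pent-1-yn-1-yl]trimethylsilane | C[Si](C)(C)C#CCCCc1ccoc1 | intermediate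
15 | 3-(pent-4-yn-1-yl)furan | C#CCCCc1ccoc1 | intermediate
16 | 2-[(1E)-5-(furan-3-yl)-2-methylpent-1-en-1-yl]-4,4,5,5-tetramethyl-1,3,2-dioxaborolane | C/C(CCCc1ccoc1)=C\B1OC(C)(C)C(C)(C)O1 | intermediate
17 | {(3Z,7R)-9-[(tert-butyldimethylsilyl)oxy]-3,7-dimethylnon-3-en-1-yl}lithium (not isolated) | C/C(=C/CC[C@@H](C)CCO[Si](C)(C)C(C)(C)C)CC[Li] | intermediate
18 | lithium boronate (not isolated): pinacol boronate bearing the (E)-alkenyl group of 16 and the alkyl group of 17 on boron | [Li+].C/C(CCCc1ccoc1)=C\[B-]1(CC/C(C)=C\CC[C@@H](C)CCO[Si](C)(C)C(C)(C)C)OC(C)(C)C(C)(C)O1 | intermediate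
19 | β-iodoboronic ester (not isolated): C11 iodide and C10 pinacol boronate after migration of the C9 alkyl group to C10, anti adduct, C10 and C11 unassigned relative to C3 | CC(I)(CCCc1ccoc1)C(CC/C(C)=C\CC[C@@H](C)CCO[Si](C)(C)C(C)(C)C)B1OC(C)(C)C(C)(C)O1 | intermediate
20 | tert-butyl{[(3R,6Z,10Z)-14-(furan-3-yl)-3,7,11-trimethyltetradeca-6,10-dien-1-yl]oxy}dimethylsilane | C/C(=C/CC[C@@H](C)CCO[Si](C)(C)C(C)(C)C)CC/C=C(/C)CCCc1ccoc1 | intermediate
21 | furan endoperoxide of 20 (not isolated): 5-substituted 2,3,7-trioxabicyclo[2.2.1]hept-5-ene | C/C(=C/CC[C@@H](C)CCO[Si](C)(C)C(C)(C)C)CC/C=C(/C)CCCC1=CC2OOC1O2 | intermediate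
22 | 4-{(4Z,8Z,12R)-14-[(tert-butyldimethylsilyl)oxy]-4,8,12-trimethyltetradeca-4,8-dien-1-yl}-5-hydroxyfuran-2(5H)-one, mixture of hemiacetal epimers | C/C(=C/CC[C@@H](C)CCO[Si](C)(C)C(C)(C)C)CC/C=C(/C)CCCC1=CC(=O)OC1O | intermediate
23 | 5-hydroxy-4-[(4Z,8Z,12R)-14-hydroxy-4,8,12-trimethyltetradeca-4,8-dien-1-yl]furan-2(5H)-one (not isolated) | C/C(=C/CC[C@@H](C)CCO)CC/C=C(/C)CCCC1=CC(=O)OC1O | intermediate
24 | (3R,6Z,10Z)-14-(2,5-dioxo-2,5-dihydrofuran-3-yl)-3,7,11-trimethyltetradeca-6,10-dienoic acid | C/C(=C/CC[C@@H](C)CC(=O)O)CC/C=C(/C)CCCC1=CC(=O)OC1=O | target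

Total step count: 12. Longest linear sequence: 9 steps (steps 1–6, 10, 11, 12).

Steps most likely to fail

Step 10. Boronate formation may be incomplete if the alkyllithium is quenched or metalates the furan, and the iodine-induced migration/elimination may lose stereospecificity or be accompanied by iodination of the furan. The fallback is a Normant carbocupration–alkylation, which sets out from 3-bromofuran 12 and iodide 10 and comes back at 20. Bromine–lithium exchange of 12 (n-BuLi, THF, −78 °C) gives furan-3-yllithium F1, which opens oxetane under BF3·OEt2 activation to 3-(furan-3-yl)propan-1-ol F2. CBr4/PPh3 converts this into 3-(3-bromopropyl)furan F3, and magnesium in Et2O gives [3-(furan-3-yl)propyl]magnesium bromide F4. With CuBr·SMe2 at −45 °C this adds syn to propyne (alkyl group to the internal carbon) to give [(1Z)-5-(furan-3-yl)-2-methylpent-1-en-1-yl]copper F5. Alkylation of F5 with 10 in THF in the presence of HMPA and P(OEt)3 proceeds with retention and should give 20 with C9 cis to C12.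

Step 11. Singlet oxygen may react competitively in an ene reaction at the two trisubstituted olefins. The fallback replaces the cycloaddition by an anodic two-electron oxidation that discriminates by oxidation potential; it sets out from 20 and comes back at 24. Constant-current electrolysis of 20 in methanol (graphite anode, Et4NOTs, −20 °C, about 2 F/mol; Clauson-Kaas-type methoxylation) should give tert-butyl{[(3R,6Z,10Z)-14-(2,5-dimethoxy-2,5-dihydrofuran-3-yl)-3,7,11-trimethyltetradeca-6,10-dien-1-yl]oxy}dimethylsilane F6. Jones reagent in acetone then hydrolyses both acetals and the silyl ether and oxidises the ring carbons and C1, leading directly to 24.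

Step 9. Borylcupration may occur with the wrong regiochemistry, or the terminal alkyne may be diverted into a copper acetylide. The fallback is a Negishi carboalumination, which sets out from 15 and comes back at 16. Me3Al with catalytic Cp2ZrCl2 in CH2Cl2 adds methyl and aluminium syn to give [(1E)-5-(furan-3-yl)-2-methylpent-1-en-1-yl]dimethylalane F7. Iodine at −30 °C converts it with retention into 3-[(4E)-5-iodo-4-methylpent-4-en-1-yl]furan F8. Iodine–lithium exchange (t-BuLi, Et2O, −78 °C) gives [(1E)-5-(furan-3-yl)-2-methylpent-1-en-1-yl]lithium F9, which is borylated with 2-isopropoxy-4,4,5,5-tetramethyl-1,3,2-dioxaborolane to give 16.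

Further compounds
F1 | step 10 | furan-3-yllithium | [Li]c1ccoc1
F2 | step 10 | 3-(furan-3-yl)propan-1-ol | OCCCc1ccoc1
F3 | step 10 | 3-(3-bromopropyl)furan | BrCCCc1ccoc1
F4 | step 10 | [3-(furan-3-yl)propyl]magnesium bromide | Br[Mg]CCCc1ccoc1
F5 | step 10 | [(1Z)-5-(furan-3-yl)-2-methylpent-1-en-1-yl]copper | C/C(CCCc1ccoc1)=C/[Cu]
F6 | step 11 | tert-butyl{[(3R,6Z,10Z)-14-(2,5-dimethoxy-2,5-dihydrofuran-3-yl)-3,7,11-trimethyltetradeca-6,10-dien-1-yl]oxy}dimethylsilane | C/C(=C/CC[C@@H](C)CCO[Si](C)(C)C(C)(C)C)CC/C=C(/C)CCCC1=CC(OC)OC1OC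
F7 | step 9 | [(1E)-5-(furan-3-yl)-2-methylpent-1-en-1-yl]dimethylalane | C/C(CCCc1ccoc1)=C\[Al](C)C
F8 | step 9 | 3-[(4E)-5-iodo-4-methylpent-4-en-1-yl]furan | C/C(CCCc1ccoc1)=C\I
F9 | step 9 | [(1E)-5-(furan-3-yl)-2-methylpent-1-en-1-yl]lithium | C/C(CCCc1ccoc1)=C\[Li]
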